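# Proposed synthesis of (2E)-3-(2,2-dimethyl-2H-chromen-6-yl)-1-[(2R)-4-hydroxy-2-(2-hydroxypropan-2-yl)-2,3-dihydro-1-benzofuran-5-yl]prop-2-en-1-one (CNP0302034.2)

## The problem

The target joins two bicyclic aryl units through an E-enone. The carbonyl sits on C5 of a 4-hydroxy-2,3-dihydro-1-benzofuran (benzene ring A fused to dihydrofuran ring B), and the β-carbon sits on C6 of a 2,2-dimethyl-2H-chromene (benzene ring C fused to pyran ring D). There is one stereocentre, C2 of ring B, which carries the 2-hydroxypropan-2-yl group and must be R. No second stereocentre exists to relay from, so it has to be set by a chiral reagent or catalyst; once it is a plain ether carbon it is configurationally safe. Ring A carries four contiguous substituents (O1 on C7a, CH2 on C3a, OH on C4, acyl on C5), so the acyl group must be placed ortho to the C4 oxygen without touching C7. The sensitive groups are the enone (a Michael acceptor that the C4 phenol can attack), the electron-rich styrenyl alkene of ring D, the tertiary alcohol, and ring B itself, which opens by β-elimination of phenoxide if C3 is deprotonated. What opens the way to the key step is that the CH2 carbon C3 (on C3a) and the ether oxygen O1 (on C7a) sit on adjacent carbons of ring A and are both bonded to C2. Ring A together with these two atoms therefore maps onto an ortho-quinone methide, and C2 onto a one-carbon partner that can carry an ester as the precursor of the C(CH3)2OH group.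

## Retrosynthesis

**29 to 27 (no skeletal cut).** The C4 phenol and the tertiary alcohol of target 29 are masked as the MOM ether and trimethylsilyl ether of 27. MOM is chosen because it serves twice earlier: it differentiates the two phenols of the starting aldehyde and it directs metalation to C5. The forward step must be an acid treatment mild enough for the chromene, the enone and the carbinol.

**27 to 16 and 24 (cut C5–C(O)).** The aryl–acyl bond is cut, giving the ring A/B unit 16, which has a C–H at C5, and the Weinreb amide 24, which already holds the E-alkene. The neighbouring cut at Cα=Cβ (aldol condensation) needs a separate acetylation step first. A three-component carbonylative cut needs an aryl iodide and CO. The forward reaction must lithiate C5 selectively next to the MOM group and add 1,2 to the unsaturated amide.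

**24 to 22 and 23, then 22 to 19, then 17 and 18.** The aryl–Cβ bond of 24 is cut by a Mizoroki–Heck disconnection to bromochromene 22 and acrylamide 23. Ring D of 22 is opened by a propargyl Claisen disconnection to ether 19, made from 4-bromophenol 17 and the propargylic chloride 18. All three precursors are simple, and the bromine of 17 ends up para to oxygen, which is C6 of the chromene.

**16 to 15 to 13 (cut both C–CH3 bonds).** The silyl ether 16 comes from carbinol 15, and the two methyl groups of 15 are removed to leave methyl ester 13. The ester is the group that stabilises the ylide in the key step. The forward Grignard addition must not epimerise C2, which is α to the carbonyl only at this stage.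

**13 to 5 and 9 (cut O1–C2 and C2–C3; key disconnection).** Both bonds to C2 are cut at once. Ring B disappears, ring A becomes the quinone methide precursor 5, and C2 with its ester becomes the ammonium salt 9. Cutting only O1–C2 would require a chain with a stereodefined leaving group or epoxide. Cutting only C2–C3 would require a C–H functionalisation. The two-bond cut reduces the problem to a phenol sulfone and a bromoacetate-derived salt. The forward reaction must form both bonds and decide the C2 configuration in the ring closure.

**9 to 7 and 8, and 7 to 6.** The salt 9 is the quaternisation product of 9-O-methylquinidine 7 with methyl bromoacetate 8, and 7 is the methyl ether of quinidine 6. The C9 hydroxyl is capped because a free hydroxyl could lactonise onto the methyl ester within the salt under carbonate.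

**5 to 3 and 4, then 3 to 2 to 1.** The C–S bond of sulfone 5 is cut to benzylic alcohol 3 and sulfinate 4. Alcohol 3 comes from aldehyde 2, the mono-MOM ether of 2,6-dihydroxybenzaldehyde 1. The MOM group is installed first because the second hydroxyl of 2 is held in a hydrogen bond to the aldehyde, so mono-protection is selective. This order also avoids the unprotected 2,6-dihydroxybenzyl alcohol, which self-condenses readily.

## Roads not taken

**Alternative 1: carbonylative Heck union.**
- **Cut.** The carbonyl carbon is removed and both C5–C(O) and C(O)–Cα are broken. This leads to three components: the aryl iodide 2-[(2R)-5-iodo-4-(methoxymethoxy)-2,3-dihydro-1-benzofuran-2-yl]propan-2-ol A2, carbon monoxide, and the vinylchromene 6-ethenyl-2,2-dimethyl-2H-chromene A3.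
- **Forward step.** Pd(OAc)2, di(1-adamantyl)butylphosphine and NEt3 under CO would take A2 through oxidative addition to zerovalent palladium, CO insertion, insertion of A3 and β-hydride elimination. The product is the E-enone (2E)-3-(2,2-dimethyl-2H-chromen-6-yl)-1-[(2R)-2-(2-hydroxypropan-2-yl)-4-(methoxymethoxy)-2,3-dihydro-1-benzofuran-5-yl]prop-2-en-1-one A1. Compound A1 has the same structure as intermediate 28 of the chosen route.
- **Merits.** The conditions are neutral and tolerate the free tertiary alcohol, so no silyl ether is needed on the way to A1. The metal is catalytic, and no strong base meets the assembled enone.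
- **Weak points.** The road does not address C2 at all, so A2 must still be made in enantiopure form. A2 would come from 15 by the same kind of C5 lithiation followed by iodination, which is one step more than direct acylation, and A3 needs its own preparation from 22. The electron-rich, ortho-alkoxy aryl iodide A2 inserts CO slowly, so direct Heck arylation of A3 without CO uptake competes. Pressurised CO is required.
- **Comparison.** In mildness at the union this road is better than the chosen plan. The chosen plan offers a two-component acylation without CO and one step fewer at the junction. Its key step is spent on the stereocentre, which is the harder problem.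

**Alternative 2: asymmetric epoxidation, then 5-exo phenoxide closure.**
- **Cut.** Only O1–C2 is cut, back to the prenylarene 1,3-bis{[tert-butyl(dimethyl)silyl]oxy}-2-(3-methylbut-2-en-1-yl)benzene A5.
- **Forward step.** A chiral dioxirane from a fructose-derived ketone and KHSO5 (Shi epoxidation) would convert A5 into the epoxide (3S)-3-[(2,6-bis{[tert-butyl(dimethyl)silyl]oxy}phenyl)methyl]-2,2-dimethyloxirane A6. Bu4NF in the same flask would free a phenoxide that opens A6 at the secondary carbon with inversion, giving the diol (2R)-2-(2-hydroxypropan-2-yl)-2,3-dihydro-1-benzofuran-4-ol A4.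
- **Merits.** Both events are known reaction types on this substrate class. The carbinol arrives with the ring, so no Grignard step is needed. The symmetry of A5 makes the two phenoxides equivalent. In precedent and predictability this road is stronger than the chosen plan.
- **Weak points.** By the spiro transition-state model, the ketone from D-fructose is expected to give the enantiomer of A6 and hence the enantiomer of A4. The (2R) series needs A6 itself and therefore the enantiomeric ketone, which requires a longer preparation from L-sorbose. A5 needs C-prenylation between two oxygens and a protecting-group exchange. A4 must be re-protected before the C5 acylation to reach 15.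
- **Comparison.** The chosen plan sets against this a chiral controller that is cheap in both pseudoenantiomeric forms and is recovered, and a three-step precursor. The price is a key step beyond current precedent.

**Alternative 3: cobalt metalloradical C–H alkylation closing C2–C3.**
- **Cut.** Only C2–C3 is cut, back to the tosylhydrazone N'-[(E)-{2-[tert-butyl(dimethyl)silyl]oxy-6-[2-methyl-2-(triethylsilyloxy)propoxy]phenyl}methylidene]-4-methylbenzenesulfonohydrazide A8.
- **Forward step.** Cs2CO3 would decompose A8 to its diazo form in the flask. [Co(Por*)], the divalent cobalt complex of a D2-symmetric chiral amidoporphyrin Por*, would turn this into a carbene radical at the future C3. A 1,5-hydrogen abstraction from the O–CH2 group and radical recombination would close ring B. The product is the bis-silyl ether tert-butyl(dimethyl){[(2R)-2-[2-(triethylsilyloxy)propan-2-yl]-2,3-dihydro-1-benzofuran-4-yl]oxy}silane A7.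
- **Merits.** The chiral controller is catalytic. The carbinol carbon is present from the start, so A7 needs no Grignard step. A8 derives from the same aldehyde 1 by O-alkylation, silylation and hydrazone formation.
- **Weak points.** The porphyrin ligand is a multistep preparation. The abstracted C–H is flanked by a fully substituted carbon, so recombination at a congested radical must still be enantioselective. A7 carries two different silyl ethers, and its aryl silyl ether would have to be exchanged for MOM before the C5 lithiation, which adds steps after A7.
- **Comparison.** In catalyst economy this road is better, and the radical closure to A7 lies closer to established reactivity than step 6 does. The chosen plan offers a commercially derived alkaloid in either pseudoenantiomeric form and shorter access to the precursor.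

Key step: step 6

Assumption: the sense of induction of the O-methylquinidinium group cannot be derived from the substituted cases; 9-O-methylquinidine is written, and the pseudoenantiomeric 9-O-methylquinine would replace it, with no other change, if the closure favoured the (2S)-ester.

## Route

Step 1
Reactants: 1 2,6-dihydroxybenzaldehyde
Product: 2 2-hydroxy-6-(methoxymethoxy)benzaldehyde
Conditions: MOMCl (1.05 equiv), i-Pr2NEt, CH2Cl2, 0 °C to rt
Reagents that add atoms: chloromethyl methyl ether, COCCl
Why: Williamson-type O-alkylation (MOM protection); the two hydroxyls of 1 are equivalent, and after the first alkylation the remaining one is locked in a hydrogen bond to the aldehyde and is much less nucleophilic, so one equivalent should stop at the mono-ether.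

Step 2
Reactants: 2 2-hydroxy-6-(methoxymethoxy)benzaldehyde
Product: 3 2-(hydroxymethyl)-3-(methoxymethoxy)phenol
Conditions: NaBH4, MeOH, 0 °C
Reagents that add atoms: none
Why: Borohydride reduction of an aldehyde; at 0 °C with a small excess of hydride the ortho-hydroxybenzyl alcohol should not be reduced further, and the MOM acetal is inert to hydride and mild base.

Step 3
Reactants: 3 2-(hydroxymethyl)-3-(methoxymethoxy)phenol; 4 sodium 4-methylbenzenesulfinate
Product: 5 3-(methoxymethoxy)-2-[(4-methylphenyl)sulfonylmethyl]phenol
Conditions: 4 (2 equiv), AcOH, THF–H2O, rt to 40 °C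
Reagents that add atoms: none
Why: Acid-promoted SN1-type dehydrative sulfonylation of an ortho-hydroxybenzylic alcohol: loss of water gives a benzylic cation stabilised by both ortho oxygens, which sulfinate captures at sulfur; acetic acid should be enough for this activated alcohol and too weak to hydrolyse the aryl MOM acetal at this temperature.

Step 4
Reactants: 6 quinidine [(S)-[(2R,4S,5R)-5-ethenyl-1-azabicyclo[2.2.2]octan-2-yl](6-methoxyquinolin-4-yl)methanol]
Product: 7 9-O-methylquinidine [(2R,4S,5R)-5-ethenyl-2-[(S)-methoxy(6-methoxyquinolin-4-yl)methyl]-1-azabicyclo[2.2.2]octane]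
Conditions: NaH, DMF, 0 °C; then MeI (1.0 equiv), 0 °C to rt
Reagents that add atoms: iodomethane, CI
Why: Williamson ether synthesis; the preformed sodium alkoxide of the C9 hydroxyl should be methylated faster than the quinuclidine nitrogen is quaternised when one equivalent of MeI is used, and no stereocentre is touched.

Step 5
Reactants: 7 9-O-methylquinidine; 8 methyl bromoacetate
Product: 9 N-(2-methoxy-2-oxoethyl)-9-O-methylquinidinium bromide [(1S,2R,4S,5R)-5-ethenyl-2-[(S)-methoxy(6-methoxyquinolin-4-yl)methyl]-1-(2-methoxy-2-oxoethyl)-1-azabicyclo[2.2.2]octan-1-ium bromide]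
Conditions: THF, rt
Reagents that add atoms: none
Why: Menshutkin quaternisation; the sp3 bridgehead quinuclidine nitrogen is far more nucleophilic than the quinoline nitrogen and should displace bromide from the α-bromo ester, and the salt should precipitate from THF; the configuration at the new ammonium centre is dictated by the bicyclic cage.

Step 6
Reactants: 5 3-(methoxymethoxy)-2-[(4-methylphenyl)sulfonylmethyl]phenol; 9 N-(2-methoxy-2-oxoethyl)-9-O-methylquinidinium bromide
Product: 13 methyl (2R)-4-(methoxymethoxy)-2,3-dihydro-1-benzofuran-2-carboxylate, via ortho-quinone methide 10 (not isolated), via ammonium ylide 11 (not isolated), via phenoxide betaine 12 (not isolated)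
Conditions: 9 (1.3 equiv), Cs2CO3 (2.5 equiv), CH2Cl2, 0 °C to rt, slow addition of 5
Reagents that add atoms: none
Why: Proposed new method: Cs2CO3 deprotonates phenol 5, whose phenoxide expels 4-methylbenzenesulfinate to give ortho-quinone methide 10, and it deprotonates salt 9 to the ester-stabilised ammonium ylide 11. The ylide carbon adds to the exocyclic CH2 of 10 in a conjugate addition that restores the aromatic ring and forms C2–C3, giving phenoxide betaine 12. The phenoxide then displaces the quinuclidinium nitrogen at the same carbon in a 5-exo-tet SN2 closure that forms O1–C2 with inversion, closes ring B and releases amine 7 for recovery. The closest known reaction type is the (4+1) annulation of substituted ortho-quinone methides with cinchona-derived ammonium ylides to trans-2,3-disubstituted dihydrobenzofurans, together with the ammonium-ylide cyclopropanation of enones, where the same addition–displacement sequence is controlled by O-methylated cinchona amines; a quinone methide with an unsubstituted CH2 terminus, where C2 is the only stereocentre, has not been shown. C2 is controlled by the chiral quinuclidinium leaving group: the ammonium-bearing carbon of 12 is acidic between N+ and the ester and epimerises through an ylide, so the two diastereomeric betaines equilibrate, and the (S)-configured one, which gives (2R)-13 by inversion, is assumed to close faster because the C9 aryl(methoxy)methyl arm lies away from the incoming phenoxide. The step needs enantioselectivity in this closure and chemoselectivity for ylide capture over self-condensation of the unhindered quinone methide. The latter should be secured by slow release of 10 in the presence of excess 11 and by the MOM-oxy group, which makes 10 a doubly vinylogous ester; acyl transfer from the methyl ester to the phenoxide is reversible, whereas the SN2 closure is not.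

Step 7
Reactants: 13 methyl (2R)-4-(methoxymethoxy)-2,3-dihydro-1-benzofuran-2-carboxylate
Product: 15 2-[(2R)-4-(methoxymethoxy)-2,3-dihydro-1-benzofuran-2-yl]propan-2-ol, via methyl ketone 14 (not isolated)
Conditions: MeMgBr (3.5 equiv), THF, −20 to 0 °C; aq NH4Cl
Reagents that add atoms: methylmagnesium bromide, C[Mg]Br
Why: Double Grignard addition to an ester through ketone 14; as with lactate-type α-alkoxy esters, carbonyl addition at low temperature should outrun enolisation, so C2 should keep its configuration, and the MOM ether is inert.

Step 8
Reactants: 15 2-[(2R)-4-(methoxymethoxy)-2,3-dihydro-1-benzofuran-2-yl]propan-2-ol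
Product: 16 ({2-[(2R)-4-(methoxymethoxy)-2,3-dihydro-1-benzofuran-2-yl]propan-2-yl}oxy)(trimethyl)silane
Conditions: TMSCl, imidazole, DMF, rt
Reagents that add atoms: chlorotrimethylsilane, C[Si](C)(C)Cl
Why: Silyl ether formation on a tertiary alcohol; it removes the only acidic proton before the lithiation, and the basic conditions leave the MOM ether alone (silyl triflates are avoided because they can cleave aryl MOM ethers).

Step 9
Reactants: 17 4-bromophenol; 18 3-chloro-3-methylbut-1-yne
Product: 19 1-bromo-4-[(2-methylbut-3-yn-2-yl)oxy]benzene
Conditions: K2CO3, KI, CuI (cat.), acetone, 56 °C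
Reagents that add atoms: none
Why: Williamson-type O-propargylation of a phenoxide with a tertiary propargylic chloride, assisted by iodide and CuI; this is the standard entry to aryl 1,1-dimethylpropargyl ethers.

Step 10
Reactants: 19 1-bromo-4-[(2-methylbut-3-yn-2-yl)oxy]benzene
Product: 22 6-bromo-2,2-dimethyl-2H-chromene, via allenylphenol 20 (not isolated), via dienone 21 (not isolated)
Conditions: PhNEt2, 190 °C
Reagents that add atoms: none
Why: Aromatic propargyl Claisen rearrangement cascade: the [3,3] shift and tautomerisation give allenylphenol 20, a 1,5-hydrogen shift gives dienone 21, and oxa-6π electrocyclisation closes ring D; both ortho positions are equivalent and the bromine ends up at C6.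

Step 11
Reactants: 22 6-bromo-2,2-dimethyl-2H-chromene; 23 N-methoxy-N-methylprop-2-enamide
Product: 24 (2E)-3-(2,2-dimethyl-2H-chromen-6-yl)-N-methoxy-N-methylprop-2-enamide
Conditions: Pd(OAc)2 (cat.), P(o-tol)3, Et3N, DMF, 100 °C
Reagents that add atoms: none
Why: Mizoroki–Heck reaction; oxidative addition of the aryl bromide to zerovalent palladium, β-selective insertion of the acrylamide and syn β-hydride elimination should give the E-alkene, and the cis-disubstituted alkene of ring D is much less reactive towards carbopalladation than the terminal acrylamide.

Step 12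
Reactants: 16 ({2-[(2R)-4-(methoxymethoxy)-2,3-dihydro-1-benzofuran-2-yl]propan-2-yl}oxy)(trimethyl)silane; 24 (2E)-3-(2,2-dimethyl-2H-chromen-6-yl)-N-methoxy-N-methylprop-2-enamide
Product: 27 (2E)-3-(2,2-dimethyl-2H-chromen-6-yl)-1-[(2R)-4-(methoxymethoxy)-2-{2-[(trimethylsilyl)oxy]propan-2-yl}-2,3-dihydro-1-benzofuran-5-yl]prop-2-en-1-one, via aryllithium 25 (not isolated), via tetrahedral adduct 26 (not isolated)
Conditions: s-BuLi, TMEDA, THF, −78 °C; then 24, −78 to −20 °C; aq NH4Cl
Reagents that add atoms: none
Why: Directed ortho-metalation followed by Weinreb ketone synthesis; the chelating MOM group should direct lithiation to C5, the only position ortho to it, in preference to C7 beside the weaker-coordinating ring oxygen, and aryllithium 25 should add 1,2 to the amide to give the chelated adduct 26, which holds until work-up and releases the E-enone without over-addition.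

Step 13
Reactants: 27 (2E)-3-(2,2-dimethyl-2H-chromen-6-yl)-1-[(2R)-4-(methoxymethoxy)-2-{2-[(trimethylsilyl)oxy]propan-2-yl}-2,3-dihydro-1-benzofuran-5-yl]prop-2-en-1-one
Product: 29 (2E)-3-(2,2-dimethyl-2H-chromen-6-yl)-1-[(2R)-4-hydroxy-2-(2-hydroxypropan-2-yl)-2,3-dihydro-1-benzofuran-5-yl]prop-2-en-1-one, via MOM ether 28 (not isolated)
Conditions: aq HCl (2 M), MeOH, rt to 40 °C
Reagents that add atoms: none
Why: Acid-catalysed solvolysis of the silyl ether (giving 28) and acetal exchange of the MOM ether in methanol; the MOM group ortho to the ketone is among the easier aryl MOM ethers to cleave, dilute acid should spare the tertiary alcohol, the chromene and the enone, and C2 is not involved.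

## Compound list

1 | 2,6-dihydroxybenzaldehyde | O=Cc1c(O)cccc1O | starting material
2 | 2-hydroxy-6-(methoxymethoxy)benzaldehyde | COCOc1cccc(O)c1C=O | intermediate
3 | 2-(hydroxymethyl)-3-(methoxymethoxy)phenol | COCOc1cccc(O)c1CO | intermediate
4 | sodium 4-methylbenzenesulfinate | Cc1ccc(cc1)S(=O)[O-].[Na+] | starting material
5 | 3-(methoxymethoxy)-2-[(4-methylphenyl)sulfonylmethyl]phenol | COCOc1cccc(O)c1CS(=O)(=O)c1ccc(C)cc1 | intermediate
6 | quinidine, (S)-[(2R,4S,5R)-5-ethenyl-1-azabicyclo[2.2.2]octan-2-yl](6-methoxyquinolin-4-yl)methanol | COC1=CC2=C(C=CN=C2C=C1)[C@@H]([C@H]3C[C@@H]4CCN3C[C@@H]4C=C)O | starting material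
7 | 9-O-methylquinidine, (2R,4S,5R)-5-ethenyl-2-[(S)-methoxy(6-methoxyquinolin-4-yl)methyl]-1-azabicyclo[2.2.2]octane | COC1=CC2=C(C=CN=C2C=C1)[C@@H]([C@H]3C[C@@H]4CCN3C[C@@H]4C=C)OC | intermediate
8 | methyl bromoacetate | COC(=O)CBr | starting material
9 | N-(2-methoxy-2-oxoethyl)-9-O-methylquinidinium bromide, (1S,2R,4S,5R)-5-ethenyl-2-[(S)-methoxy(6-methoxyquinolin-4-yl)methyl]-1-(2-methoxy-2-oxoethyl)-1-azabicyclo[2.2.2]octan-1-ium bromide (quaternised at the quinuclidine nitrogen) | COC1=CC2=C(C=CN=C2C=C1)[C@@H]([C@H]3C[C@@H]4CC[N@@+]3(CC(=O)OC)C[C@@H]4C=C)OC.[Br-] | intermediate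
10 | 5-(methoxymethoxy)-6-methylidenecyclohexa-2,4-dien-1-one (ortho-quinone methide) | C=C1C(=O)C=CC=C1OCOC | intermediate (not isolated)
11 | ammonium ylide of 9, (9-O-methylquinidinium-1-yl)(methoxycarbonyl)methanide | COC1=CC2=C(C=CN=C2C=C1)[C@@H]([C@H]3C[C@@H]4CC[N@@+]3([CH-]C(=O)OC)C[C@@H]4C=C)OC | intermediate (not isolated)
12 | phenoxide betaine, 2-[(2S)-3-methoxy-2-(9-O-methylquinidinium-1-yl)-3-oxopropyl]-3-(methoxymethoxy)phenolate (the diastereomer that closes to 13) | COC1=CC2=C(C=CN=C2C=C1)[C@@H]([C@H]3C[C@@H]4CC[N@@+]3([C@@H](Cc5c([O-])cccc5OCOC)C(=O)OC)C[C@@H]4C=C)OC | intermediate (not isolated)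
13 | methyl (2R)-4-(methoxymethoxy)-2,3-dihydro-1-benzofuran-2-carboxylate | COCOc1cccc2c1C[C@H](C(=O)OC)O2 | intermediate
14 | 1-[(2R)-4-(methoxymethoxy)-2,3-dihydro-1-benzofuran-2-yl]ethan-1-one | COCOc1cccc2c1C[C@H](C(C)=O)O2 | intermediate (not isolated)
15 | 2-[(2R)-4-(methoxymethoxy)-2,3-dihydro-1-benzofuran-2-yl]propan-2-ol | COCOc1cccc2c1C[C@H](C(C)(C)O)O2 | intermediate
16 | ({2-[(2R)-4-(methoxymethoxy)-2,3-dihydro-1-benzofuran-2-yl]propan-2-yl}oxy)(trimethyl)silane | COCOc1cccc2c1C[C@H](C(C)(C)O[Si](C)(C)C)O2 | intermediate
17 | 4-bromophenol | Oc1ccc(Br)cc1 | starting material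
18 | 3-chloro-3-methylbut-1-yne | C#CC(C)(C)Cl | starting material
19 | 1-bromo-4-[(2-methylbut-3-yn-2-yl)oxy]benzene | C#CC(C)(C)Oc1ccc(Br)cc1 | intermediate
20 | 4-bromo-2-(3-methylbuta-1,2-dien-1-yl)phenol | CC(C)=C=Cc1cc(Br)ccc1O | intermediate (not isolated)
21 | 4-bromo-6-(3-methylbut-2-en-1-ylidene)cyclohexa-2,4-dien-1-one | CC(C)=CC=C1C=C(Br)C=CC1=O | intermediate (not isolated)
22 | 6-bromo-2,2-dimethyl-2H-chromene | CC1(C)C=Cc2cc(Br)ccc2O1 | intermediate
23 | N-methoxy-N-methylprop-2-enamide | C=CC(=O)N(C)OC | starting material
24 | (2E)-3-(2,2-dimethyl-2H-chromen-6-yl)-N-methoxy-N-methylprop-2-enamide | CC1(C)C=Cc2cc(/C=C/C(=O)N(C)OC)ccc2O1 | intermediate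
25 | [(2R)-4-(methoxymethoxy)-2-{2-[(trimethylsilyl)oxy]propan-2-yl}-2,3-dihydro-1-benzofuran-5-yl]lithium | COCOc1c([Li])ccc2c1C[C@H](C(C)(C)O[Si](C)(C)C)O2 | intermediate (not isolated)
26 | lithium alkoxide of the N-methoxy-N-methyl hemiaminal formed from 25 and 24 (both configurations at the new carbinol carbon, 2R in ring B) | CC1(C)C=Cc2cc(/C=C/C(O[Li])(N(C)OC)c3ccc4c(c3OCOC)C[C@H](C(C)(C)O[Si](C)(C)C)O4)ccc2O1 | intermediate (not isolated)
27 | (2E)-3-(2,2-dimethyl-2H-chromen-6-yl)-1-[(2R)-4-(methoxymethoxy)-2-{2-[(trimethylsilyl)oxy]propan-2-yl}-2,3-dihydro-1-benzofuran-5-yl]prop-2-en-1-one | CC1(C)C=Cc2cc(/C=C/C(=O)c3ccc4c(c3OCOC)C[C@H](C(C)(C)O[Si](C)(C)C)O4)ccc2O1 | intermediate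
28 | (2E)-3-(2,2-dimethyl-2H-chromen-6-yl)-1-[(2R)-2-(2-hydroxypropan-2-yl)-4-(methoxymethoxy)-2,3-dihydro-1-benzofuran-5-yl]prop-2-en-1-one | CC1(C)C=Cc2cc(/C=C/C(=O)c3ccc4c(c3OCOC)C[C@H](C(C)(C)O)O4)ccc2O1 | intermediate (not isolated)
29 | (2E)-3-(2,2-dimethyl-2H-chromen-6-yl)-1-[(2R)-4-hydroxy-2-(2-hydroxypropan-2-yl)-2,3-dihydro-1-benzofuran-5-yl]prop-2-en-1-one | CC1(C)C=Cc2cc(/C=C/C(=O)c3ccc4c(c3O)C[C@H](C(C)(C)O)O4)ccc2O1 | target

## Step count and risk

Total step count: 13. Longest linear sequence: 8 steps (steps 1, 2, 3, 6, 7, 8, 12, 13).

**Step 6 (key step, proposed new method).**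
- **What may go wrong.** The closure may discriminate poorly between the two diastereomeric betaines, because no C3 substituent reinforces the bias of the ammonium group as it does in the substituted cases. The unhindered quinone methide may self-condense faster than the ylide captures it. The betaine phenoxide may attack the methyl ester in a six-membered lactonisation instead of displacing the amine. Carbonate may slowly epimerise the α-aryloxy ester once formed.
- **Fallback (known chemistry).** It sets out from aldehyde 2 and methyl bromoacetate 8. Condensation with K2CO3 in DMF at 90 °C (phenol O-alkylation, intramolecular aldol closure and dehydration) should give methyl 4-(methoxymethoxy)-1-benzofuran-2-carboxylate F1. Conjugate reduction of F1 with Mg in MeOH should give racemic methyl 4-(methoxymethoxy)-2,3-dihydro-1-benzofuran-2-carboxylate F2. Preparative chromatography of F2 on a chiral stationary phase would then deliver the (2R)-enantiomer, and the route is rejoined at 13. The (2S)-ester can be racemised with DBU and recycled.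

**Step 3.**
- **What may go wrong.** The MOM acetal may hydrolyse under the acid needed to ionise the benzylic alcohol. The benzylic cation may alkylate the electron-rich ring of a second molecule instead of being captured by sulfinate.
- **Fallback.** It sets out from 1 and installs the acid-labile group last. NaBH4 reduction at 0 °C should give 2-(hydroxymethyl)benzene-1,3-diol F3, and F3 is used at once. Treatment with excess 4 in aqueous HCO2H should give 2-[(4-methylphenyl)sulfonylmethyl]benzene-1,3-diol F4. Mono-alkylation of F4 with one equivalent of MOMCl and i-Pr2NEt, with recycling of recovered diol, returns to the route at 5.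

**Step 12.**
- **What may go wrong.** The hindered aryllithium may act as a base or a conjugate donor towards 24 instead of adding to the amide carbonyl. The freed N,O-dimethylhydroxylamine may add to the enone on work-up. Lithiation could also stray to C7 or to the benzylic C3, where it would open ring B.
- **Fallback.** It replaces the acylation by an aldol condensation and sets out from 16 and 22. The same lithiation of 16 and quenching with N-methoxy-N-methylacetamide should give 1-[(2R)-4-(methoxymethoxy)-2-{2-[(trimethylsilyl)oxy]propan-2-yl}-2,3-dihydro-1-benzofuran-5-yl]ethan-1-one F5. Bromine–lithium exchange on 22 with n-BuLi and formylation with DMF should give 2,2-dimethyl-2H-chromene-6-carbaldehyde F6. Claisen–Schmidt condensation of F5 with F6 (KOH, EtOH–H2O, rt), under which the trimethylsilyl ether is expected to be lost, returns to the route at 28. Compound 28 is then carried through the acid treatment of step 13.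

**Step 13.**
- **What may go wrong.** Under acid the freed C4 phenol may add to the enone to give the flavanone-type isomer. The alkene of ring D may be hydrated, or the tertiary alcohol may ionise, before the MOM ether is fully cleaved.
- **Fallback.** It removes the protecting groups before the enone and the chromene are present, and sets out from 16 and 22. The methyl ketone F5 and the aldehyde F6 are made as described under step 12. F5 is treated with aqueous HCl in MeOH to give 1-[(2R)-4-hydroxy-2-(2-hydroxypropan-2-yl)-2,3-dihydro-1-benzofuran-5-yl]ethan-1-one F7. Base-mediated Claisen–Schmidt condensation of F7 with F6 (KOH, EtOH, rt) returns to the route at 29.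

Further compounds
F1 | step 6 | methyl 4-(methoxymethoxy)-1-benzofuran-2-carboxylate | COCOc1cccc2oc(C(=O)OC)cc12
F2 | step 6 | racemic methyl 4-(methoxymethoxy)-2,3-dihydro-1-benzofuran-2-carboxylate | COCOc1cccc2c1CC(C(=O)OC)O2
F3 | step 3 | 2-(hydroxymethyl)benzene-1,3-diol | OCc1c(O)cccc1O
F4 | step 3 | 2-[(4-methylphenyl)sulfonylmethyl]benzene-1,3-diol | Cc1ccc(cc1)S(=O)(=O)Cc1c(O)cccc1O
F5 | step 12 | 1-[(2R)-4-(methoxymethoxy)-2-{2-[(trimethylsilyl)oxy]propan-2-yl}-2,3-dihydro-1-benzofuran-5-yl]ethan-1-one | COCOc1c(C(C)=O)ccc2c1C[C@H](C(C)(C)O[Si](C)(C)C)O2
F6 | step 12 | 2,2-dimethyl-2H-chromene-6-carbaldehyde | CC1(C)C=Cc2cc(C=O)ccc2O1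
F7 | step 13 | 1-[(2R)-4-hydroxy-2-(2-hydroxypropan-2-yl)-2,3-dihydro-1-benzofuran-5-yl]ethan-1-one | CC(=O)c1ccc2c(c1O)C[C@H](C(C)(C)O)O2
A1 | alternative 1 | (2E)-3-(2,2-dimethyl-2H-chromen-6-yl)-1-[(2R)-2-(2-hydroxypropan-2-yl)-4-(methoxymethoxy)-2,3-dihydro-1-benzofuran-5-yl]prop-2-en-1-one | CC1(C)C=Cc2cc(/C=C/C(=O)c3ccc4c(c3OCOC)C[C@H](C(C)(C)O)O4)ccc2O1
A2 | alternative 1 | 2-[(2R)-5-iodo-4-(methoxymethoxy)-2,3-dihydro-1-benzofuran-2-yl]propan-2-ol | COCOc1c(I)ccc2c1C[C@H](C(C)(C)O)O2
A3 | alternative 1 | 6-ethenyl-2,2-dimethyl-2H-chromene | C=Cc1ccc2OC(C)(C)C=Cc2c1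
A4 | alternative 2 | (2R)-2-(2-hydroxypropan-2-yl)-2,3-dihydro-1-benzofuran-4-ol | Oc1cccc2c1C[C@H](C(C)(C)O)O2
A5 | alternative 2 | 1,3-bis{[tert-butyl(dimethyl)silyl]oxy}-2-(3-methylbut-2-en-1-yl)benzene | CC(C)=CCc1c(O[Si](C)(C)C(C)(C)C)cccc1O[Si](C)(C)C(C)(C)C
A6 | alternative 2 | (3S)-3-[(2,6-bis{[tert-butyl(dimethyl)silyl]oxy}phenyl)methyl]-2,2-dimethyloxirane | CC1(C)O[C@H]1Cc1c(O[Si](C)(C)C(C)(C)C)cccc1O[Si](C)(C)C(C)(C)C
A7 | alternative 3 | tert-butyl(dimethyl){[(2R)-2-[2-(triethylsilyloxy)propan-2-yl]-2,3-dihydro-1-benzofuran-4-yl]oxy}silane | CC(C)(C)[Si](C)(C)Oc1cccc2c1C[C@H](C(C)(C)O[Si](CC)(CC)CC)O2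
A8 | alternative 3 | N'-[(E)-{2-[tert-butyl(dimethyl)silyl]oxy-6-[2-methyl-2-(triethylsilyloxy)propoxy]phenyl}methylidene]-4-methylbenzenesulfonohydrazide | Cc1ccc(cc1)S(=O)(=O)N/N=C/c1c(O[Si](C)(C)C(C)(C)C)cccc1OCC(C)(C)O[Si](CC)(CC)CC
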